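**Retrosynthetic overview**
1. Desertorin A ⇒ chemoselective double 4‑O‑methylation of a bis(4‑hydroxycoumarin) ⇒ both pyranone rings closed last and together by double carbonate annulation of a bis(o‑hydroxyacetophenone) biaryl.
2. The ring‑B acetyl comes from an aryl bromide installed by chiral‑phosphoric‑acid‑catalysed desymmetrizing bromination of a prochiral 2‑aryl‑5‑methylresorcinol. This is the key step: it sets the axis, so no atroposelective aryl–aryl coupling is needed.
3. Ring B is not coupled as an arene. It is attached as 5‑methylcyclohexane‑1,3‑dione by Pd enolate arylation and then dehydrogenated to the σ‑symmetric resorcinol.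
4. Ring order: ring A arene (purchased) → ring B carbocycle attached and aromatized → axis desymmetrized → both pyranones.

**Assumption:** the SMILES carries no axial descriptor, so I target the natural atropisomer, which I take to be (M) (assigned from memory of the literature). Viewed along C6→C8′, the shortest turn from C7–OH (front) to C8a′–O1′ (rear) is counter‑clockwise. The opposite catalyst enantiomer in Step 5 gives the (P) series. Compound 1 is taken as commercial; if not, it is one Hoesch step from orcinol.

---

**Step 1**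
Reactants: 1 (1‑(2,4‑dihydroxy‑6‑methylphenyl)ethan‑1‑one), 2 (N‑bromosuccinimide)
Product: 3, 1‑(3‑bromo‑4,6‑dihydroxy‑2‑methylphenyl)ethan‑1‑one
Conditions: NBS (1.0 equiv), MeCN, 0 °C
Reagents that add atoms: N‑bromosuccinimide, O=C1CCC(=O)N1Br
Why: Electrophilic aromatic bromination; the methyl‑flanked carbon is para to the chelated OH and ortho to the free OH, and acyl‑orcinols halogenate there rather than between the two OH groups.

**Step 2**
Reactants: 3, 4 (chloromethyl methyl ether)
Product: 5, 1‑[3‑bromo‑4,6‑bis(methoxymethoxy)‑2‑methylphenyl]ethan‑1‑one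
Conditions: MOMCl (3 equiv), i‑Pr2NEt (4 equiv), cat. Bu4NI, CH2Cl2, 0→40 °C
Reagents that add atoms: MOMCl, COCCl
Why: Phenol O‑alkylation (acetal ether formation); it removes the phenoxide para to Br before the Pd step and places an O‑MOM ortho to the future axis as the hydrogen‑bond acceptor for Step 5.

**Step 3**
Reactants: 5, 6 (5‑methylcyclohexane‑1,3‑dione, 1.5 equiv)
Product: 7, 2‑[3‑acetyl‑4,6‑bis(methoxymethoxy)‑2‑methylphenyl]‑3‑hydroxy‑5‑methylcyclohex‑2‑en‑1‑one (enol form of the 2‑aryl‑1,3‑dione; C5 racemic and tautomerically labile)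
Conditions: Pd(OAc)2 (5 mol %), XPhos (10 mol %), K3PO4 (3 equiv), 1,4‑dioxane, 100 °C
Reagents that add atoms: none beyond reactant 6, CC1CC(=O)CC(=O)C1
Why: Pd‑catalysed α‑arylation of a 1,3‑dione enolate (Buchwald–Hartwig‑type enolate arylation); the bulky biarylphosphine allows C–C reductive elimination with a di‑ortho‑substituted bromide, and K3PO4 deprotonates only the dione (pKa ≈ 5), not the methyl ketone.

**Step 4**
Reactants: 7
Product: 8, 1‑[3‑(2,6‑dihydroxy‑4‑methylphenyl)‑4,6‑bis(methoxymethoxy)‑2‑methylphenyl]ethan‑1‑one (prochiral axis; ring B has a local mirror plane)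
Conditions: 10 % Pd/C, mesitylene, 165 °C, Ar sweep (–H2)
Reagents that add atoms: none
Why: Catalytic dehydrogenative aromatization of a dihydroresorcinol gives the σ‑symmetric resorcinol with no protecting groups; the C5 stereocentre disappears and the axis is not yet stereogenic, so heat costs nothing.

**Step 5 (key step)**
Reactants: 8, 9 (N‑bromophthalimide)
Product: 10, (M)‑1‑[3‑(3‑bromo‑2,6‑dihydroxy‑4‑methylphenyl)‑4,6‑bis(methoxymethoxy)‑2‑methylphenyl]ethan‑1‑one
Conditions: TRIP‑type BINOL phosphoric acid (10 mol %; a single enantiomer, whichever gives 10), N‑bromophthalimide (1.2 equiv), CH2Cl2/toluene, −20 °C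
Reagents that add atoms: N‑bromophthalimide, O=C1N(Br)C(=O)c2ccccc12
Why: Chiral Brønsted‑acid‑catalysed desymmetrizing electrophilic bromination of a 2‑arylresorcinol. The phosphoric acid bridges a resorcinol OH and the N‑bromoimide, with the ortho O‑MOM of ring A as a second anchor, so one of the two enantiotopic methyl‑flanked carbons is brominated. The slight excess of reagent over‑brominates the minor enantiomer to the achiral dibromide, which raises the ee. The catalyst hand that gives (M) is fixed in a pilot run by anomalous‑dispersion X‑ray of the bromide; I cannot predict it with confidence.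

**Step 6**
Reactants: 10, 11 (tributyl(1‑ethoxyvinyl)stannane), 12 (water)
Product: 13, (M)‑1‑[3‑(3‑acetyl‑2,6‑dihydroxy‑4‑methylphenyl)‑4,6‑dihydroxy‑2‑methylphenyl]ethan‑1‑one
Conditions: Pd(P‑t‑Bu3)2 (5 mol %), CsF, dioxane, 60 °C; then 3 M HCl, MeOH/THF, 45 °C
Reagents that add atoms: tributyl(1‑ethoxyvinyl)stannane, CCCC[Sn](CCCC)(CCCC)C(=C)OCC; water, O
Why: Stille coupling with an acetyl‑anion equivalent; the acid step hydrolyses the enol ether to the methyl ketone and removes both MOM groups, and no bond at the axis is touched.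

**Step 7**
Reactants: 13, 14 (diethyl carbonate)
Product: 15, (M)‑4,4′,7,7′‑tetrahydroxy‑5,5′‑dimethyl‑2H,2′H‑[6,8′‑bichromene]‑2,2′‑dione
Conditions: NaH (10 equiv), (EtO)2CO/THF, 65–80 °C; then 1 M NaOH, rt; HCl
Reagents that add atoms: diethyl carbonate, CCOC(=O)OCC
Why: Twofold Claisen‑type C‑acylation of the methyl ketone enolates and lactonization (the classical 4‑hydroxycoumarin synthesis). Only the OH ortho to each acetyl can close, which fixes O1′ next to the axis in ring B and O1 remote from it in ring A. The NaOH wash removes any 7‑O‑carbonates. The buttressed tetra‑ortho axis is expected to survive; ee is checked by chiral HPLC.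

**Step 8**
Reactants: 15, 16 (methanol)
Product: 17, (M)‑desertorin A
Conditions: MeOH, cat. conc. H2SO4, 3 Å MS, 65 °C
Reagents that add atoms: methanol, CO
Why: Acid‑catalysed vinylogous Fischer esterification; only the 4‑OH groups (vinylogous carboxylic acids) undergo addition–elimination at C4, the phenolic 7‑OH groups are inert, and thermodynamic control favours 4‑methoxycoumarin over 2‑methoxychromone.

---

**Compound list** (SMILES cannot encode the biaryl axis; the (M) descriptor is carried in the name)

1 | 1‑(2,4‑dihydroxy‑6‑methylphenyl)ethan‑1‑one | CC(=O)c1c(C)cc(O)cc1O | starting material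
2 | N‑bromosuccinimide | O=C1CCC(=O)N1Br | starting material
3 | 1‑(3‑bromo‑4,6‑dihydroxy‑2‑methylphenyl)ethan‑1‑one | CC(=O)c1c(C)c(Br)c(O)cc1O | intermediate
4 | chloromethyl methyl ether | COCCl | starting material
5 | 1‑[3‑bromo‑4,6‑bis(methoxymethoxy)‑2‑methylphenyl]ethan‑1‑one | CC(=O)c1c(C)c(Br)c(OCOC)cc1OCOC | intermediate
6 | 5‑methylcyclohexane‑1,3‑dione | CC1CC(=O)CC(=O)C1 | starting material
7 | 2‑[3‑acetyl‑4,6‑bis(methoxymethoxy)‑2‑methylphenyl]‑3‑hydroxy‑5‑methylcyclohex‑2‑en‑1‑one (racemic enol) | CC(=O)c1c(C)c(C2=C(O)CC(C)CC2=O)c(OCOC)cc1OCOC | intermediate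
8 | 1‑[3‑(2,6‑dihydroxy‑4‑methylphenyl)‑4,6‑bis(methoxymethoxy)‑2‑methylphenyl]ethan‑1‑one (achiral) | CC(=O)c1c(C)c(-c2c(O)cc(C)cc2O)c(OCOC)cc1OCOC | intermediate
9 | N‑bromophthalimide | O=C1N(Br)C(=O)c2ccccc12 | starting material
10 | (M)‑1‑[3‑(3‑bromo‑2,6‑dihydroxy‑4‑methylphenyl)‑4,6‑bis(methoxymethoxy)‑2‑methylphenyl]ethan‑1‑one | CC(=O)c1c(C)c(-c2c(O)cc(C)c(Br)c2O)c(OCOC)cc1OCOC | intermediate
11 | tributyl(1‑ethoxyvinyl)stannane | CCCC[Sn](CCCC)(CCCC)C(=C)OCC | starting material
12 | water | O | starting material
13 | (M)‑1‑[3‑(3‑acetyl‑2,6‑dihydroxy‑4‑methylphenyl)‑4,6‑dihydroxy‑2‑methylphenyl]ethan‑1‑one | CC(=O)c1c(C)c(-c2c(O)cc(C)c(C(C)=O)c2O)c(O)cc1O | intermediate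
14 | diethyl carbonate | CCOC(=O)OCC | starting material
15 | (M)‑4,4′,7,7′‑tetrahydroxy‑5,5′‑dimethyl‑6,8′‑bicoumarin | Oc1cc(=O)oc2cc(O)c(-c3c(O)cc(C)c4c(O)cc(=O)oc34)c(C)c12 | intermediate
16 | methanol | CO | starting material
17 | (M)‑desertorin A | COc1cc(=O)oc2cc(O)c(-c3c(O)cc(C)c4c(OC)cc(=O)oc34)c(C)c12 | target

**Total steps:** 8. **Longest linear sequence:** 8 (fully linear from 1).

**Three steps most likely to fail, with fallbacks**
1. **Step 5** (ee on a substrate with extra acetyl and MOM acceptors). Fallback: unselective NBS monobromination to rac‑10, resolution by chiral SFC or as diastereomeric bis‑camphanates, and recycling of the wrong enantiomer by hydrodebromination (H2, Pd/C, Et3N) back to prochiral 8.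
2. **Step 3** (enolate arylation with a di‑ortho‑substituted, electron‑rich bromide). Fallback: abandon the dione; Suzuki–Miyaura coupling of 5 with 2,6‑bis(benzyloxy)‑4‑methylphenylboronic acid, then hydrogenolysis, gives the same compound 8 and makes Step 4 unnecessary.
3. **Step 8** (4‑OH versus 7‑OH selectivity, and slow addition at C4 next to the peri methyl). Fallback: a protecting‑group end‑game: benzylate the two non‑chelated phenols of 13 (BnBr, K2CO3), annulate as in Step 7, methylate with Me2SO4/K2CO3, then H2, Pd/C.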